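**Plan**

Retrosynthesis (primed locants: dihydronaphthalene half, aromatic ring C and partly saturated ring D; unprimed: naphthalene half, acetyl-bearing ring A and phenolic ring B): (a) retro-aldol cut of C1′–C2′ in ring D to an achiral biaryl keto-aldehyde; (b) cut of the C7–C7′ biaryl bond (Suzuki–Miyaura); (c) cut of the aryl–CH2 bond of the enone chain (γ-arylation of mesityl oxide); (d) cut of ring A across C1–C2 and C3–C4 (toluate Michael–Dieckmann annulation).
Enabling feature: in ring D, C2′ is both α to the acetyl carbonyl and allylic to C3′=C4′, and C1′ is a benzylic carbinol peri to the C8′ phenol; ring D is therefore a β-ketol whose open form is a ring C salicylaldehyde carrying a γ-aryl enone with a doubly activated benzylic CH2 (future C4′).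
Forward order: ring B arene, then ring A annulated onto it; separately ring C arene with masked formyl group and enone chain; biaryl bond; unmasking; ring D closed last by a polyketide-like aldol.
Stereochemistry: C1′ (S) and C2′ (R, trans to C1′–OH) are both created in the last step under control of D-proline.

Key step: step 12

Remark: the biaryl bond carries only two ortho substituents (two hydroxyl groups), so it is assumed to rotate freely and no axial configuration is planned.

**Step 1**
Reactants: 1 2-bromo-5-methylphenol
Product: 2 3-bromo-2-hydroxy-6-methylbenzaldehyde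
Conditions: MgCl2, Et3N, (CH2O)n, MeCN, reflux; then 1 M HCl
Reagents that add atoms: paraformaldehyde (formaldehyde), C=O
Why: Casnati–Skattebøl ortho-formylation, in which the magnesium phenoxide delivers formaldehyde to the only free ortho position and a second equivalent of formaldehyde oxidises the hydroxymethyl intermediate, so the 1,2,3,4-substitution pattern of ring B arises regiospecifically.

**Step 2**
Reactants: 2 3-bromo-2-hydroxy-6-methylbenzaldehyde
Product: 3 3-bromo-2-(methoxymethoxy)-6-methylbenzaldehyde
Conditions: MOMCl, iPr2NEt, CH2Cl2, 0 °C to rt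
Reagents that add atoms: chloromethyl methyl ether, COCCl
Why: O-alkylation of the phenol gives a MOM ether that should tolerate chlorite, lithium amide and the palladium steps and is removed only in step 11.

**Step 3**
Reactants: 3 3-bromo-2-(methoxymethoxy)-6-methylbenzaldehyde
Product: 4 3-bromo-2-(methoxymethoxy)-6-methylbenzoic acid
Conditions: NaClO2, NaH2PO4, 2-methylbut-2-ene, t-BuOH/H2O, rt
Reagents that add atoms: sodium chlorite, [Na+].[O-]Cl=O
Why: Pinnick oxidation converts the hindered aryl aldehyde into the acid without touching the aryl bromide or the MOM ether, the alkene scavenging hypochlorous acid.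

**Step 4**
Reactants: 4 3-bromo-2-(methoxymethoxy)-6-methylbenzoic acid
Product: 5 methyl 3-bromo-2-(methoxymethoxy)-6-methylbenzoate
Conditions: MeI, K2CO3, DMF, rt
Reagents that add atoms: iodomethane, CI
Why: SN2 alkylation of the carboxylate esterifies the di-ortho-substituted acid, for which Fischer esterification would be slow, and gives the o-toluate needed for annulation.

**Step 5**
Reactants: 5 methyl 3-bromo-2-(methoxymethoxy)-6-methylbenzoate; 6 (E)-4-methoxypent-3-en-2-one
Product: 8 1-[7-bromo-1-hydroxy-8-(methoxymethoxy)-3-methylnaphthalen-2-yl]ethan-1-one, via methoxytetralone 7 (not isolated)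
Conditions: LiN(iPr)2 (2.3 equiv), THF, −78 °C; then 6, −78 °C to rt; sat. aq. NH4Cl
Reagents that add atoms: none
Why: Staunton–Weinreb annulation, in which lateral lithiation of the o-toluate, conjugate addition to the β-methoxy enone, Dieckmann closure onto the ester and loss of methanol from 7 build ring A directly as the aromatic 2-acetyl-3-methyl-1-naphthol, the aryl bromide being inert to the amide base at −78 °C.

**Step 6**
Reactants: 9 5-bromo-2-chlorophenol
Product: 10 6-bromo-3-chloro-2-hydroxybenzaldehyde
Conditions: MgCl2, Et3N, (CH2O)n, MeCN, reflux; then 1 M HCl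
Reagents that add atoms: paraformaldehyde (formaldehyde), C=O
Why: the same magnesium-mediated ortho-formylation as in step 1 must use the one remaining ortho position (between OH and C–Br), as in the known formylation of 2,5-dihalophenols, and so fixes the substitution pattern of ring C.

**Step 7**
Reactants: 10 6-bromo-3-chloro-2-hydroxybenzaldehyde
Product: 11 6-bromo-3-chloro-2-(methoxymethoxy)benzaldehyde
Conditions: MOMCl, iPr2NEt, CH2Cl2, 0 °C to rt
Reagents that add atoms: chloromethyl methyl ether, COCCl
Why: O-alkylation protects the phenol so that the formyl group can be acetalised and the arene carried through two base-mediated palladium couplings.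

**Step 8**
Reactants: 11 6-bromo-3-chloro-2-(methoxymethoxy)benzaldehyde
Product: 12 1-bromo-4-chloro-2-(dimethoxymethyl)-3-(methoxymethoxy)benzene
Conditions: HC(OMe)3, MeOH, PPTS (cat.), rt; Et3N quench
Reagents that add atoms: trimethyl orthoformate, COC(OC)OC; methanol, CO
Why: acid-catalysed acetalisation with orthoformate as water scavenger masks the formyl group against the carbonate and phosphate bases of steps 9 and 10, the mild pyridinium acid leaving the aryl MOM ether intact.

**Step 9**
Reactants: 12 1-bromo-4-chloro-2-(dimethoxymethyl)-3-(methoxymethoxy)benzene; 13 mesityl oxide (4-methylpent-3-en-2-one)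
Product: 14 (E)-5-[4-chloro-2-(dimethoxymethyl)-3-(methoxymethoxy)phenyl]-4-methylpent-3-en-2-one
Conditions: Pd(OAc)2 (5 mol %), PPh3 (15 mol %), Cs2CO3, 13 (4 equiv), DMF, 100 °C
Reagents that add atoms: none
Why: palladium-catalysed γ-arylation of an α,β-unsaturated ketone through its extended caesium dienolate (vinylogous ketone arylation) should occur at C–Br in preference to C–Cl with the PPh3 catalyst and at the unhindered γ-terminus, and the E/Z composition of the product is immaterial because both isomers give the same dienamine in step 12.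

**Step 10**
Reactants: 8 1-[7-bromo-1-hydroxy-8-(methoxymethoxy)-3-methylnaphthalen-2-yl]ethan-1-one; 14 (E)-5-[4-chloro-2-(dimethoxymethyl)-3-(methoxymethoxy)phenyl]-4-methylpent-3-en-2-one
Product: 16 (E)-5-{4-[7-acetyl-8-hydroxy-1-(methoxymethoxy)-6-methylnaphthalen-2-yl]-2-(dimethoxymethyl)-3-(methoxymethoxy)phenyl}-4-methylpent-3-en-2-one, via pinacol boronate 15 (not isolated)
Conditions: Pd2(dba)3 (2 mol %), XPhos (8 mol %), bis(pinacolato)diboron (1.1 equiv), KOAc, 1,4-dioxane, 100 °C; then 14, aq. K3PO4, 90 °C
Reagents that add atoms: none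
Why: one-pot Miyaura borylation of aryl bromide 8 and Suzuki–Miyaura coupling of boronate 15 with aryl chloride 14, in which the bulky dialkylbiarylphosphine permits oxidative addition into the C–Cl bond and union of two ortho-oxygenated partners, forms the C7–C7′ bond while acetal, MOM ethers and enone are tolerated.

**Step 11**
Reactants: 16 (E)-5-{4-[7-acetyl-8-hydroxy-1-(methoxymethoxy)-6-methylnaphthalen-2-yl]-2-(dimethoxymethyl)-3-(methoxymethoxy)phenyl}-4-methylpent-3-en-2-one
Product: 17 3-(7-acetyl-1,8-dihydroxy-6-methylnaphthalen-2-yl)-2-hydroxy-6-[(E)-2-methyl-4-oxopent-2-en-1-yl]benzaldehyde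
Conditions: 3 M aq. HCl, THF/MeOH, 0 °C to rt; pH 6 phosphate buffer; used without delay
Reagents that add atoms: water, O
Why: acid hydrolysis cleaves both aryl MOM ethers and the dimethyl acetal, and low temperature with short contact time is chosen because enolisation of the enone towards the benzylic γ-carbon, the entry to unwanted acid-mediated cyclodehydration, should be much slower than acetal hydrolysis.

**Step 12**
Reactants: 17 3-(7-acetyl-1,8-dihydroxy-6-methylnaphthalen-2-yl)-2-hydroxy-6-[(E)-2-methyl-4-oxopent-2-en-1-yl]benzaldehyde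
Product: 19 1-[(1S,2R)-7-(7-acetyl-1,8-dihydroxy-6-methylnaphthalen-2-yl)-1,8-dihydroxy-3-methyl-1,2-dihydronaphthalen-2-yl]ethan-1-one, via dienamine 18 (not isolated)
Conditions: D-proline (30 mol %), DMSO, 20 °C, argon; pH 7 phosphate buffer
Reagents that add atoms: none
Why: Proposed new method: D-proline condenses with the side-chain ketone of 17 to an iminium ion, loss of a proton from the doubly activated benzylic CH2 gives dienamine 18, whose α-carbon (future C2′) attacks the formyl carbon (future C1′) while the carboxylic acid hydrogen-bonds the formyl oxygen, and hydrolysis of the product iminium releases 19 and the catalyst; the step is argued from mechanism because an enantioselective aldol ring closure through a dienamine made from a γ-aryl enone has no direct precedent. The closest known reactions are the proline-catalysed 6-enolexo aldolisation of dialdehydes and keto-aldehydes (Houk–List transition state) and α-selective dienamine catalysis of enals. Ring D closes in the 6-(enolexo)-exo-trig mode, the alternatives through the γ-carbon or the acetyl methyl group requiring a four- or an eight-membered ring. C1′ is controlled by the catalyst, since in the D-proline transition state the enamine should add to the Si face of the formyl group (mirror image of the Re-face addition known for L-proline), which gives 1′S. C2′ is controlled by the enamine geometry (E, with C3′ trans to nitrogen), which places the developing hydroxyl and acetyl groups gauche and pseudo-equatorial, that is trans, and on the same catalyst face gives 2′R. The step needs chemoselectivity for the enone over the ring A acetyl group (an aryl ketone flanked by two ortho substituents and held in a hydrogen bond to the C1 hydroxyl, so unable to form an enamine), a cis arrangement of ring C and C2′ across C3′=C4′ (reached because iminium and dienamine interconvert through the benzylic position), an activated and conformationally fixed aldehyde (hydrogen bond from the free C8′ phenol) and arrest at the β-ketol stage (neutral medium, ambient temperature, no added base).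

**Compound list**

1 | 2-bromo-5-methylphenol | Cc1ccc(Br)c(O)c1 | starting material
2 | 3-bromo-2-hydroxy-6-methylbenzaldehyde | Cc1ccc(Br)c(O)c1C=O | intermediate
3 | 3-bromo-2-(methoxymethoxy)-6-methylbenzaldehyde | Cc1ccc(Br)c(OCOC)c1C=O | intermediate
4 | 3-bromo-2-(methoxymethoxy)-6-methylbenzoic acid | Cc1ccc(Br)c(OCOC)c1C(=O)O | intermediate
5 | methyl 3-bromo-2-(methoxymethoxy)-6-methylbenzoate | Cc1ccc(Br)c(OCOC)c1C(=O)OC | intermediate
6 | (E)-4-methoxypent-3-en-2-one | CO/C(C)=C/C(C)=O | starting material
7 | 2-acetyl-7-bromo-3-methoxy-8-(methoxymethoxy)-3-methyl-3,4-dihydronaphthalen-1(2H)-one (mixture of stereoisomers, not isolated) | COCOc1c(Br)ccc2CC(C)(OC)C(C(C)=O)C(=O)c12 | intermediate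
8 | 1-[7-bromo-1-hydroxy-8-(methoxymethoxy)-3-methylnaphthalen-2-yl]ethan-1-one | COCOc1c(Br)ccc2cc(C)c(C(C)=O)c(O)c12 | intermediate
9 | 5-bromo-2-chlorophenol | Oc1cc(Br)ccc1Cl | starting material
10 | 6-bromo-3-chloro-2-hydroxybenzaldehyde | O=Cc1c(Br)ccc(Cl)c1O | intermediate
11 | 6-bromo-3-chloro-2-(methoxymethoxy)benzaldehyde | O=Cc1c(Br)ccc(Cl)c1OCOC | intermediate
12 | 1-bromo-4-chloro-2-(dimethoxymethyl)-3-(methoxymethoxy)benzene | COC(OC)c1c(Br)ccc(Cl)c1OCOC | intermediate
13 | mesityl oxide (4-methylpent-3-en-2-one) | CC(=O)C=C(C)C | starting material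
14 | (E)-5-[4-chloro-2-(dimethoxymethyl)-3-(methoxymethoxy)phenyl]-4-methylpent-3-en-2-one | CC(=O)/C=C(\C)Cc1ccc(Cl)c(OCOC)c1C(OC)OC | intermediate
15 | 1-[1-hydroxy-8-(methoxymethoxy)-3-methyl-7-(4,4,5,5-tetramethyl-1,3,2-dioxaborolan-2-yl)naphthalen-2-yl]ethan-1-one (not isolated) | COCOc1c(B2OC(C)(C)C(C)(C)O2)ccc2cc(C)c(C(C)=O)c(O)c12 | intermediate
16 | (E)-5-{4-[7-acetyl-8-hydroxy-1-(methoxymethoxy)-6-methylnaphthalen-2-yl]-2-(dimethoxymethyl)-3-(methoxymethoxy)phenyl}-4-methylpent-3-en-2-one | CC(=O)/C=C(\C)Cc1ccc(-c2ccc3cc(C)c(C(C)=O)c(O)c3c2OCOC)c(OCOC)c1C(OC)OC | intermediate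
17 | 3-(7-acetyl-1,8-dihydroxy-6-methylnaphthalen-2-yl)-2-hydroxy-6-[(E)-2-methyl-4-oxopent-2-en-1-yl]benzaldehyde | CC(=O)/C=C(\C)Cc1ccc(-c2ccc3cc(C)c(C(C)=O)c(O)c3c2O)c(O)c1C=O | intermediate
18 | (R)-1-{(2E,4Z)-5-[4-(7-acetyl-1,8-dihydroxy-6-methylnaphthalen-2-yl)-2-formyl-3-hydroxyphenyl]-4-methylpenta-2,4-dien-2-yl}pyrrolidine-2-carboxylic acid (dienamine, not isolated) | OC(=O)[C@H]1CCCN1/C(C)=C/C(C)=C\c1ccc(-c2ccc3cc(C)c(C(C)=O)c(O)c3c2O)c(O)c1C=O | intermediate
19 | 1-[(1S,2R)-7-(7-acetyl-1,8-dihydroxy-6-methylnaphthalen-2-yl)-1,8-dihydroxy-3-methyl-1,2-dihydronaphthalen-2-yl]ethan-1-one | CC(=O)c1c(C)cc2ccc(-c3ccc4c(c3O)[C@@H](O)[C@H](C(C)=O)C(C)=C4)c(O)c2c1O | target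

**Step count**

Total: 12 steps. Longest linear sequence: 8 steps (steps 1 to 5, then 10 to 12).

**Steps most likely to fail**

1. Step 12 (Proposed new method). What may go wrong: slow iminium and dienamine formation from the hindered β,β-disubstituted enone; incomplete facial control or erosion of the trans and enantiomeric purity through reversible aldol and retro-aldol; onward dehydration of the β-ketol with aromatisation of ring D. Fallback with known chemistry, in which the configuration comes from separation and not from a catalyst: setting out from 17, ring D is closed without chiral induction by ordinary base-mediated aldol addition through the extended enolate, which adds to aldehydes at its α-carbon (DBU, 0.2 equiv, THF, −20 °C, buffered quench). This should give the racemic trans ketol, that is 19 together with its mirror image, the (1R,2S)-enantiomer of 19 F1. Preparative HPLC on a chiral stationary phase (amylose tris(3,5-dimethylphenylcarbamate)) then separates F1 and returns to the route at 19.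

2. Step 11. What may go wrong: acid-promoted aldol condensation between the newly unveiled formyl group and the dienol of the enone followed by loss of water, or incomplete cleavage of the MOM ethers under conditions mild enough to avoid it. Fallback that keeps the future formyl carbon at the alcohol oxidation level so that the acid step meets no aldehyde: setting out from 10, NaBH4 in MeOH gives 3-bromo-6-chloro-2-(hydroxymethyl)phenol F2, and 2,2-dimethoxypropane with PPTS in acetone ties phenol and benzylic alcohol together as 5-bromo-8-chloro-2,2-dimethyl-4H-1,3-benzodioxine F3. γ-Arylation with 13 under the conditions of step 9 gives (E)-5-(8-chloro-2,2-dimethyl-4H-1,3-benzodioxin-5-yl)-4-methylpent-3-en-2-one F4. Borylation of 8 and coupling under the conditions of step 10 (through 15) gives (E)-5-{8-[7-acetyl-8-hydroxy-1-(methoxymethoxy)-6-methylnaphthalen-2-yl]-2,2-dimethyl-4H-1,3-benzodioxin-5-yl}-4-methylpent-3-en-2-one F5. Aqueous HCl in THF/MeOH removes acetonide and MOM ether to give (E)-5-[4-(7-acetyl-1,8-dihydroxy-6-methylnaphthalen-2-yl)-3-hydroxy-2-(hydroxymethyl)phenyl]-4-methylpent-3-en-2-one F6. Oxidation of the salicyl alcohol with MnO2 in CH2Cl2 under neutral conditions returns to the route at 17.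

3. Step 9. What may go wrong: competing arylation at the acetyl methyl group through the cross-conjugated enolate, a second arylation at the now more acidic benzylic position, and base-induced self-condensation of 13. Fallback by Heck chemistry: setting out from 12, Heck reaction with 4-methylpent-4-en-2-ol (Pd(OAc)2, P(o-tol)3, Et3N, DMF, 90 °C) gives (E)-5-[4-chloro-2-(dimethoxymethyl)-3-(methoxymethoxy)phenyl]-4-methylpent-4-en-2-ol F7. Dess–Martin periodinane in CH2Cl2 gives (E)-5-[4-chloro-2-(dimethoxymethyl)-3-(methoxymethoxy)phenyl]-4-methylpent-4-en-2-one F8, and catalytic DBU moves the double bond into conjugation, returning to the route at 14.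

**Further compounds**

F1 | step 12 | (1R,2S)-enantiomer of 19, 1-[(1R,2S)-7-(7-acetyl-1,8-dihydroxy-6-methylnaphthalen-2-yl)-1,8-dihydroxy-3-methyl-1,2-dihydronaphthalen-2-yl]ethan-1-one | CC(=O)c1c(C)cc2ccc(-c3ccc4c(c3O)[C@H](O)[C@@H](C(C)=O)C(C)=C4)c(O)c2c1O
F2 | step 11 | 3-bromo-6-chloro-2-(hydroxymethyl)phenol | OCc1c(Br)ccc(Cl)c1O
F3 | step 11 | 5-bromo-8-chloro-2,2-dimethyl-4H-1,3-benzodioxine | CC1(C)OCc2c(Br)ccc(Cl)c2O1
F4 | step 11 | (E)-5-(8-chloro-2,2-dimethyl-4H-1,3-benzodioxin-5-yl)-4-methylpent-3-en-2-one | CC(=O)/C=C(\C)Cc1ccc(Cl)c2OC(C)(C)OCc12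
F5 | step 11 | (E)-5-{8-[7-acetyl-8-hydroxy-1-(methoxymethoxy)-6-methylnaphthalen-2-yl]-2,2-dimethyl-4H-1,3-benzodioxin-5-yl}-4-methylpent-3-en-2-one | CC(=O)/C=C(\C)Cc1ccc(-c3ccc4cc(C)c(C(C)=O)c(O)c4c3OCOC)c2OC(C)(C)OCc12
F6 | step 11 | (E)-5-[4-(7-acetyl-1,8-dihydroxy-6-methylnaphthalen-2-yl)-3-hydroxy-2-(hydroxymethyl)phenyl]-4-methylpent-3-en-2-one | CC(=O)/C=C(\C)Cc1ccc(-c2ccc3cc(C)c(C(C)=O)c(O)c3c2O)c(O)c1CO
F7 | step 9 | (E)-5-[4-chloro-2-(dimethoxymethyl)-3-(methoxymethoxy)phenyl]-4-methylpent-4-en-2-ol | CC(O)C/C(C)=C/c1ccc(Cl)c(OCOC)c1C(OC)OC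
F8 | step 9 | (E)-5-[4-chloro-2-(dimethoxymethyl)-3-(methoxymethoxy)phenyl]-4-methylpent-4-en-2-one | CC(=O)C/C(C)=C/c1ccc(Cl)c(OCOC)c1C(OC)OC
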